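**Retrosynthetic overview**
- The target comes from O-methylation of 3-hydroxy-5,6,7,8-tetramethoxyflavone, which comes from oxygenation of the C2=C3 bond of 5,6,7,8-tetramethoxyflavone at C3.
- The feature used: the C4 carbonyl of ring C lies between C4a of ring A and the C3=C2(Ph) unit, and O1 sits on C8a next to C4a. Ring C is therefore cut at C4a–C4, C4–C3 and O1–C2 into 2-iodo-3,4,5,6-tetramethoxyphenol, carbon monoxide and phenylacetylene.
- The iodophenol comes from iodination of the single ring C–H of 2,3,4,5-tetramethoxyphenol, made by Dakin oxidation of the aldehyde from Rieche formylation of 1,2,3,4-tetramethoxybenzene.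
- Ring order: ring A is bought fully oxygenated, ring B arrives with the alkyne, and ring C is the only ring formed, in one palladium-catalysed operation.

Key step: step 4

Remark on the chemistry: the target is a planar flavone without any stereogenic element, so the compound as drawn is the only stereoisomer and no step needs stereocontrol.

**Step 1**
Reactants: 1 1,2,3,4-tetramethoxybenzene
Product: 2 2,3,4,5-tetramethoxybenzaldehyde
Conditions: Cl2CHOMe, TiCl4, CH2Cl2, 0 °C to rt; then ice/H2O
Reagents that add atoms: dichloromethyl methyl ether, COC(Cl)Cl; water, O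
Why: Rieche formylation: TiCl4 ionises the dichloromethyl ether to a chloro(methoxy)carbenium ion that attacks the electron-rich ring (Friedel–Crafts type) and the α-chloro ether is hydrolysed on work-up; the two open positions of 1 are equivalent, so only one aldehyde can form.

**Step 2**
Reactants: 2 2,3,4,5-tetramethoxybenzaldehyde
Product: 4 2,3,4,5-tetramethoxyphenol, via aryl formate 3 (not isolated)
Conditions: mCPBA, CH2Cl2, 0 °C to rt; aq. Na2SO3/NaHCO3 wash; then Et3N (cat.), MeOH, rt, under N2
Reagents that add atoms: meta-chloroperoxybenzoic acid, OOC(=O)c1cccc(Cl)c1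
Why: Dakin-type Baeyer–Villiger oxidation: in the Criegee adduct the aryl group, activated by ortho and para methoxy groups, migrates in preference to hydrogen to give formate 3, which base-catalysed methanolysis cleaves; the peracid is destroyed before the easily oxidised phenol is set free.

**Step 3**
Reactants: 4 2,3,4,5-tetramethoxyphenol
Product: 5 2-iodo-3,4,5,6-tetramethoxyphenol
Conditions: NIS, MeCN, 0 °C, dark
Reagents that add atoms: N-iodosuccinimide, O=C1CCC(=O)N1I
Why: Electrophilic aromatic iodination of a strongly activated phenol; ring A carries a single C–H, ortho to the hydroxyl group, so the iodide can only enter there.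

**Step 4**
Reactants: 5 2-iodo-3,4,5,6-tetramethoxyphenol; 6 phenylacetylene; 7 carbon monoxide
Product: 10 5,6,7,8-tetramethoxyflavone, via o-hydroxyaryl ynone 8 (not isolated), via β-diethylamino enone 9 (not isolated)
Conditions: PdCl2(dppf) (cat.), Et2NH (degassed, as solvent), CO (20 bar), 120 °C, autoclave, no copper
Reagents that add atoms: none
Why: Pd(0) formed in situ from PdCl2(dppf) inserts into the C–I bond of 5, CO insertion gives an aroylpalladium(II) iodide, and the amine-deprotonated alkyne 6 is transferred to palladium so that reductive elimination should deliver ynone 8 with the C4a–C4 and C4–C3 bonds in place. Diethylamine then adds to 8 in conjugate fashion to give enaminone 9, the ortho hydroxyl attacks the amine-bearing carbon and diethylamine is expelled, which forms O1–C2 and the aromatic γ-pyranone. The closest known reaction type is the palladium-catalysed carbonylative Sonogashira coupling/annulation of o-iodophenols with terminal alkynes in a secondary amine, which gives flavones; the only difference here is the set of methoxy groups flanking the reacting centres. Ring C closes in the 6-endo mode (6-endo-trig addition–elimination on 9 instead of 5-exo attack on the alkyne of 8, which would lead to the aurone), and no stereocentre is formed. The step needs CO insertion to outrun direct alkynylation (which would end in a 2-phenylbenzofuran) and six- over five-membered closure: the first is secured by CO pressure, the absence of copper and the ready migration of the electron-rich aryl group onto CO, the second by the secondary amine through enaminone 9. The ring fusion is fixed because iodine and hydroxyl are neighbours and ring A has no other open position.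

**Step 5**
Reactants: 10 5,6,7,8-tetramethoxyflavone
Product: 12 3-hydroxy-5,6,7,8-tetramethoxyflavone, via flavone epoxide 11 (not isolated)
Conditions: DMDO (acetone solution, excess, in portions), CH2Cl2, 0 °C to rt, dark; evaporate; then p-TsOH (cat.), CH2Cl2, rt
Reagents that add atoms: dimethyldioxirane, CC1(C)OO1
Why: Dioxirane epoxidation of the C2=C3 enol-ether bond of a flavone followed by acid-catalysed epoxide opening at C2 (oxocarbenium stabilised by O1 and phenyl) and loss of H-3, the known flavone-to-flavonol sequence; ring A has no C–H and the racemic epoxide stereocentres vanish on aromatisation.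

**Step 6**
Reactants: 12 3-hydroxy-5,6,7,8-tetramethoxyflavone
Product: 13 3,5,6,7,8-pentamethoxyflavone
Conditions: MeI, K2CO3, acetone, reflux
Reagents that add atoms: iodomethane, CI
Why: Williamson O-methylation (SN2 of the potassium flavonolate on iodomethane); the C3 hydroxyl is the only acidic site left, so only the fifth methoxy group is introduced.

**Compound list**
1 | 1,2,3,4-tetramethoxybenzene | COc1ccc(OC)c(OC)c1OC | starting material
2 | 2,3,4,5-tetramethoxybenzaldehyde | COc1cc(C=O)c(OC)c(OC)c1OC | intermediate
3 | 2,3,4,5-tetramethoxyphenyl formate (aryl formate, not isolated) | COc1cc(OC=O)c(OC)c(OC)c1OC | intermediate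
4 | 2,3,4,5-tetramethoxyphenol | COc1cc(O)c(OC)c(OC)c1OC | intermediate
5 | 2-iodo-3,4,5,6-tetramethoxyphenol | COc1c(OC)c(OC)c(I)c(O)c1OC | intermediate
6 | phenylacetylene | C#Cc1ccccc1 | starting material
7 | carbon monoxide | [C-]#[O+] | starting material
8 | 1-(2-hydroxy-3,4,5,6-tetramethoxyphenyl)-3-phenylprop-2-yn-1-one (o-hydroxyaryl ynone, not isolated) | COc1c(OC)c(OC)c(C(=O)C#Cc2ccccc2)c(O)c1OC | intermediate
9 | (E)-3-(diethylamino)-1-(2-hydroxy-3,4,5,6-tetramethoxyphenyl)-3-phenylprop-2-en-1-one (β-diethylamino enone, not isolated; E drawn, geometry of no consequence) | CCN(CC)/C(=C/C(=O)c1c(O)c(OC)c(OC)c(OC)c1OC)c1ccccc1 | intermediate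
10 | 5,6,7,8-tetramethoxyflavone (5,6,7,8-tetramethoxy-2-phenyl-4H-chromen-4-one) | COc1c(OC)c(OC)c2c(=O)cc(-c3ccccc3)oc2c1OC | intermediate
11 | 5,6,7,8-tetramethoxyflavone 2,3-epoxide (racemic, oxirane cis-fused across C2–C3; not isolated) | COc1c(OC)c(OC)c2C(=O)C3OC3(c4ccccc4)Oc2c1OC | intermediate
12 | 3-hydroxy-5,6,7,8-tetramethoxyflavone | COc1c(OC)c(OC)c2c(=O)c(O)c(-c3ccccc3)oc2c1OC | intermediate
13 | 3,5,6,7,8-pentamethoxyflavone | COc1c(OC)c(OC)c2c(=O)c(OC)c(-c3ccccc3)oc2c1OC | target

**Step count**
Total: 6 steps. Longest linear sequence: 6 steps (1 to 13); phenylacetylene and carbon monoxide enter at step 4.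

**Steps most likely to fail**

1. Step 4 (key step). Oxidative addition at the electron-rich C–I bond, flanked by two oxygen substituents, may be slow, so that reduction of the iodide or alkyne oligomerisation takes over. Alkynylation may also occur without CO uptake, or the ynone may close in the five-membered mode. Fallback, setting out from phenol 4 and returning at flavone 10: Fries-type C-acetylation of 4 with Ac2O and BF3·OEt2 at the only open ring position should give 1-(2-hydroxy-3,4,5,6-tetramethoxyphenyl)ethan-1-one F1. Claisen–Schmidt condensation of F1 with benzaldehyde (KOH, EtOH, rt) should give the 2'-hydroxychalcone (E)-1-(2-hydroxy-3,4,5,6-tetramethoxyphenyl)-3-phenylprop-2-en-1-one F2. Oxidative cyclisation of F2 with catalytic I2 in DMSO at 120–130 °C (oxa-Michael closure, then iodine-mediated dehydrogenation) should give 10, which re-enters at step 5.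

2. Step 5. Epoxidation of the vinylogous-ester double bond may stall, and long exposure to the dioxirane may degrade the electron-rich ring A. The acid treatment may also open the epoxide with ring contraction instead of enolisation. Fallback, setting out from flavone 10 and returning at flavonol 12: deprotonation at C3 with LDA in THF at −78 °C should give 3-lithio-5,6,7,8-tetramethoxyflavone F3. Quenching with B(OMe)3 should give dimethyl (5,6,7,8-tetramethoxy-4-oxo-2-phenyl-4H-chromen-3-yl)boronate F4. Oxidation of the C–B bond with H2O2 in AcOH should give 12.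

3. Step 3. The iodinating agent may oxidise the very electron-rich para-methoxyphenol (oxidative demethylation towards a quinone) faster than it iodinates the ring carbon. Fallback, setting out from phenol 4 and returning at iodophenol 5: protection with MOMCl and i-Pr2NEt in CH2Cl2 should give 1,2,3,4-tetramethoxy-5-(methoxymethoxy)benzene F5. Directed ortho-lithiation with n-BuLi in THF (−78 to 0 °C) at the only ring C–H, flanked by the MOM ether and a methoxy group, should give [2,3,4,5-tetramethoxy-6-(methoxymethoxy)phenyl]lithium F6. An iodine quench should give 1-iodo-2,3,4,5-tetramethoxy-6-(methoxymethoxy)benzene F7, and removal of the MOM group with HCl in MeOH should give 5.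

**Further compounds**
F1 | step 4 | 1-(2-hydroxy-3,4,5,6-tetramethoxyphenyl)ethan-1-one | CC(=O)c1c(O)c(OC)c(OC)c(OC)c1OC
F2 | step 4 | (E)-1-(2-hydroxy-3,4,5,6-tetramethoxyphenyl)-3-phenylprop-2-en-1-one | O=C(/C=C/c1ccccc1)c1c(O)c(OC)c(OC)c(OC)c1OC
F3 | step 5 | 3-lithio-5,6,7,8-tetramethoxyflavone | [Li]c1c(-c2ccccc2)oc2c(OC)c(OC)c(OC)c(OC)c2c1=O
F4 | step 5 | dimethyl (5,6,7,8-tetramethoxy-4-oxo-2-phenyl-4H-chromen-3-yl)boronate | COB(OC)c1c(-c2ccccc2)oc2c(OC)c(OC)c(OC)c(OC)c2c1=O
F5 | step 3 | 1,2,3,4-tetramethoxy-5-(methoxymethoxy)benzene | COCOc1cc(OC)c(OC)c(OC)c1OC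
F6 | step 3 | [2,3,4,5-tetramethoxy-6-(methoxymethoxy)phenyl]lithium | [Li]c1c(OCOC)c(OC)c(OC)c(OC)c1OC
F7 | step 3 | 1-iodo-2,3,4,5-tetramethoxy-6-(methoxymethoxy)benzene | COCOc1c(I)c(OC)c(OC)c(OC)c1OC
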